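**Strategy**

In the butenolide ring O1–C2(=O)–C3(Me)=C4(CO2H)–C5, O1 and the carboxyl carbon on C4 are 1,3-related through C5 and C4, the pattern of a β-hydroxy acid. Joining these two atoms gives a 4-alkyl oxetan-2-one. One catalytic asymmetric ketene–aldehyde [2+2] cyclocondensation on an unbranched C16 aldehyde with a remote TBS ether makes it: C4–C5 is formed, the temporary four-membered lactone is closed and C5, the only stereocentre, is set. Alkoxide then opens the lactone with retention, a dianion aldol with ethyl pyruvate adds C2–C3 at C4, and lactonisation, dehydration, deallylation and oxidation of C16 complete the diacid.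

Key step: step 3

Assumption: the (R,R) aluminium–triamine catalyst is taken to give the 4R lactone, the mirror image of the (S,S)/4S pairing expected for unbranched aldehydes; if the first batch shows the opposite sense, the antipodal ligand is used and nothing else changes.

Design notes:
- O16 is carried as a TBS ether. It should survive every step up to the last, where aqueous chromic acid removes it and oxidises C16 in one operation; a more acid-resistant silyl ether would need a separate deprotection. The carbon skeletons of aldehyde 3 and lactone 6 are unaffected.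
- The strained lactone is opened with a hard alkoxide before C4 is functionalised. The C–C bond is then made with a robust alkoxide–enolate dianion, and the C4 carboxyl travels as an allyl ester that is removed without base.
- Catalyst for step 3: the methylaluminium complex formed from AlMe3 and (R,R)-N-benzyl-N,N-bis[3-methyl-2-(trifluoromethanesulfonylamino)butyl]amine (ligand from D-valinol).

**Route**

Step 1
Reactants: 1 hexadecane-1,16-diol
Product: 2 16-[(tert-butyldimethylsilyl)oxy]hexadecan-1-ol
Conditions: NaH (1.0 equiv), THF, 50 °C; TBSCl (1.0 equiv), rt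
Reagents that add atoms: tert-butyldimethylsilyl chloride, CC(C)(C)[Si](C)(C)Cl
Why: Williamson-type O-silylation of the monosodium alkoxide, formed with one equivalent of base and more nucleophilic than the neutral hydroxyl, should favour the mono-ether of this symmetrical diol, and unreacted diol and bis-ether are separated by chromatography and recycled.

Step 2
Reactants: 2 16-[(tert-butyldimethylsilyl)oxy]hexadecan-1-ol
Product: 3 16-[(tert-butyldimethylsilyl)oxy]hexadecanal
Conditions: TEMPO (10 mol%), PhI(OAc)2 (1.1 equiv), CH2Cl2, rt
Reagents that add atoms: none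
Why: The oxoammonium-mediated (TEMPO/hypervalent iodine) alcohol oxidation stops at the aldehyde in anhydrous dichloromethane and does not touch the silyl ether.

Step 3
Reactants: 3 16-[(tert-butyldimethylsilyl)oxy]hexadecanal; 4 acetyl bromide
Product: 6 (4R)-4-{15-[(tert-butyldimethylsilyl)oxy]pentadecyl}oxetan-2-one, via ketene 5 (not isolated)
Conditions: 4 (1.9 equiv), i-Pr2NEt (1.7 equiv), (R,R)-triamine–Al(III) catalyst (10 mol%), CH2Cl2, −50 °C
Reagents that add atoms: none
Why: The amine dehydrobrominates 4 to ketene 5 (or its acylammonium enolate), the Al(III) centre activates the aldehyde, and C–C bond formation between the ketene CH2 and the aldehyde carbon (C4–C5) gives an aluminium aldolate whose oxygen then acylates the activated acyl carbon, an asynchronous formal [2+2]. The closest known reaction type is the catalytic asymmetric acyl halide–aldehyde cyclocondensation to 4-alkyl oxetan-2-ones, for which unbranched aliphatic aldehydes are the best substrate class. The oxetanone ring is closed by 4-exo-trig O-acylation of the aldolate. The single new stereocentre (C5 of the target) is set under catalyst control by the C2-symmetric triamine ligand on aluminium, which exposes one enantioface of the bound aldehyde to the nucleophile. The step needs only enantioface selectivity, and the substrate cannot oppose the catalyst because its α-carbon is an unbranched CH2 and the bulky, non-chelating silyl ether lies fifteen carbons away, while the low temperature holds back ketene dimerisation and aldehyde self-aldol.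

Step 4
Reactants: 6 (4R)-4-{15-[(tert-butyldimethylsilyl)oxy]pentadecyl}oxetan-2-one
Product: 7 prop-2-en-1-yl (3R)-18-[(tert-butyldimethylsilyl)oxy]-3-hydroxyoctadecanoate
Conditions: allyl alcohol (solvent), K2CO3 (0.2 equiv), 0 °C → rt
Reagents that add atoms: allyl alcohol (prop-2-en-1-ol), C=CCO
Why: Base-catalysed alcoholysis by the hard alkoxide (addition–elimination at the acyl carbon) is driven by release of ring strain and cleaves the acyl–oxygen bond only, so the C–O bond at the stereocentre stays intact and the 3R hydroxy ester is formed with retention.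

Step 5
Reactants: 7 prop-2-en-1-yl (3R)-18-[(tert-butyldimethylsilyl)oxy]-3-hydroxyoctadecanoate; 8 ethyl pyruvate
Product: 10 prop-2-en-1-yl (2R)-2-{15-[(tert-butyldimethylsilyl)oxy]pentadecyl}-4-hydroxy-4-methyl-5-oxooxolane-3-carboxylate (diastereomer mixture at ring C3 and C4), via open-chain aldol adduct 9 (not isolated)
Conditions: LDA (2.2 equiv), THF, −78 → −40 °C; 8 (1.5 equiv), −78 °C; AcOH, −78 °C → rt; then PPTS (cat.), CH2Cl2, rt
Reagents that add atoms: none
Why: In this Fráter–Seebach-type aldol addition the alkoxide–enolate dianion, which does not β-eliminate because its β-oxygen is already an alkoxide, attacks the strongly electrophilic ketone carbonyl of 8 through its α-carbon (C4–C3 bond), and the secondary hydroxyl of adduct 9 then lactonises onto the α-hydroxy ethyl ester (5-exo-trig, loss of ethanol); the two new stereocentres at C3 and C4 need no control because step 6 removes both, and C5 is not involved.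

Step 6
Reactants: 10 prop-2-en-1-yl (2R)-2-{15-[(tert-butyldimethylsilyl)oxy]pentadecyl}-4-hydroxy-4-methyl-5-oxooxolane-3-carboxylate
Product: 12 prop-2-en-1-yl (2R)-2-{15-[(tert-butyldimethylsilyl)oxy]pentadecyl}-4-methyl-5-oxo-2,5-dihydrofuran-3-carboxylate, via tertiary mesylate 11 (not isolated)
Conditions: MsCl (2 equiv), Et3N (4 equiv), CH2Cl2, 0 °C → rt
Reagents that add atoms: none
Why: Aldol-type dehydration by E1cB elimination: the tertiary hydroxyl is converted into its mesylate 11 and triethylamine removes the ester-activated C4–H, which places the double bond in the ring in conjugation with both carbonyl groups (an exocyclic isomer, if formed, should be drawn into the same alkene by the amine), while the base is too weak to deprotonate C5 at a useful rate.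

Step 7
Reactants: 12 prop-2-en-1-yl (2R)-2-{15-[(tert-butyldimethylsilyl)oxy]pentadecyl}-4-methyl-5-oxo-2,5-dihydrofuran-3-carboxylate
Product: 13 (2R)-2-{15-[(tert-butyldimethylsilyl)oxy]pentadecyl}-4-methyl-5-oxo-2,5-dihydrofuran-3-carboxylic acid
Conditions: Pd(PPh3)4 (5 mol%), morpholine (3 equiv), THF, rt; 1 M HCl wash
Reagents that add atoms: none
Why: Tsuji–Trost deallylation: Pd(0) ionises the allyl ester to a π-allylpalladium carboxylate and morpholine captures the allyl group, which frees the C4 carboxylic acid under nearly neutral conditions that leave the butenolide, the silyl ether and C5 untouched.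

Step 8
Reactants: 13 (2R)-2-{15-[(tert-butyldimethylsilyl)oxy]pentadecyl}-4-methyl-5-oxo-2,5-dihydrofuran-3-carboxylic acid
Product: 16 (2R)-2-(14-carboxytetradecyl)-4-methyl-5-oxo-2,5-dihydrofuran-3-carboxylic acid, via primary alcohol 14 (not isolated), via terminal aldehyde 15 (not isolated)
Conditions: Jones reagent (CrO3, aq. H2SO4), acetone, 0 °C → rt; i-PrOH quench
Reagents that add atoms: water, O
Why: Jones oxidation: the aqueous sulfuric acid of the reagent cleaves the primary silyl ether to alcohol 14 and chromic acid oxidises it through aldehyde 15 and its hydrate to the carboxylic acid, while the butenolide acid is inert to this acidic oxidant and C5 cannot epimerise under acid.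

**Compound list**

1 | hexadecane-1,16-diol | OCCCCCCCCCCCCCCCCO | starting material
2 | 16-[(tert-butyldimethylsilyl)oxy]hexadecan-1-ol | OCCCCCCCCCCCCCCCCO[Si](C)(C)C(C)(C)C | intermediate
3 | 16-[(tert-butyldimethylsilyl)oxy]hexadecanal | O=CCCCCCCCCCCCCCCCO[Si](C)(C)C(C)(C)C | intermediate
4 | acetyl bromide | CC(=O)Br | starting material
5 | ketene | C=C=O | intermediate (not isolated)
6 | (4R)-4-{15-[(tert-butyldimethylsilyl)oxy]pentadecyl}oxetan-2-one | O=C1C[C@@H](CCCCCCCCCCCCCCCO[Si](C)(C)C(C)(C)C)O1 | intermediate
7 | prop-2-en-1-yl (3R)-18-[(tert-butyldimethylsilyl)oxy]-3-hydroxyoctadecanoate | C=CCOC(=O)C[C@H](O)CCCCCCCCCCCCCCCO[Si](C)(C)C(C)(C)C | intermediate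
8 | ethyl pyruvate | CCOC(=O)C(C)=O | starting material
9 | 4-ethyl 1-(prop-2-en-1-yl) 2-[(1R)-16-[(tert-butyldimethylsilyl)oxy]-1-hydroxyhexadecyl]-3-hydroxy-3-methylbutanedioate (diastereomer mixture at C2 and C3) | CCOC(=O)C(C)(O)C(C(=O)OCC=C)[C@H](O)CCCCCCCCCCCCCCCO[Si](C)(C)C(C)(C)C | intermediate (not isolated)
10 | prop-2-en-1-yl (2R)-2-{15-[(tert-butyldimethylsilyl)oxy]pentadecyl}-4-hydroxy-4-methyl-5-oxooxolane-3-carboxylate (diastereomer mixture at C3 and C4) | C=CCOC(=O)C1[C@@H](CCCCCCCCCCCCCCCO[Si](C)(C)C(C)(C)C)OC(=O)C1(C)O | intermediate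
11 | prop-2-en-1-yl (2R)-2-{15-[(tert-butyldimethylsilyl)oxy]pentadecyl}-4-(methanesulfonyloxy)-4-methyl-5-oxooxolane-3-carboxylate | C=CCOC(=O)C1[C@@H](CCCCCCCCCCCCCCCO[Si](C)(C)C(C)(C)C)OC(=O)C1(C)OS(C)(=O)=O | intermediate (not isolated)
12 | prop-2-en-1-yl (2R)-2-{15-[(tert-butyldimethylsilyl)oxy]pentadecyl}-4-methyl-5-oxo-2,5-dihydrofuran-3-carboxylate | CC1=C(C(=O)OCC=C)[C@@H](CCCCCCCCCCCCCCCO[Si](C)(C)C(C)(C)C)OC1=O | intermediate
13 | (2R)-2-{15-[(tert-butyldimethylsilyl)oxy]pentadecyl}-4-methyl-5-oxo-2,5-dihydrofuran-3-carboxylic acid | CC1=C(C(=O)O)[C@@H](CCCCCCCCCCCCCCCO[Si](C)(C)C(C)(C)C)OC1=O | intermediate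
14 | (2R)-2-(15-hydroxypentadecyl)-4-methyl-5-oxo-2,5-dihydrofuran-3-carboxylic acid | CC1=C(C(=O)O)[C@@H](CCCCCCCCCCCCCCCO)OC1=O | intermediate (not isolated)
15 | (2R)-4-methyl-5-oxo-2-(15-oxopentadecyl)-2,5-dihydrofuran-3-carboxylic acid | CC1=C(C(=O)O)[C@@H](CCCCCCCCCCCCCCC=O)OC1=O | intermediate (not isolated)
16 | (2R)-2-(14-carboxytetradecyl)-4-methyl-5-oxo-2,5-dihydrofuran-3-carboxylic acid | CC1=C(C(=O)O)[C@@H](CCCCCCCCCCCCCCC(=O)O)OC1=O | target

**Totals**

Total step count: 8. Longest linear sequence: 8 steps (1 → 16).

**Steps most likely to fail**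

1. Step 5. What may go wrong: proton transfer from the enolisable α-keto ester to the strongly basic dianion, incomplete second deprotonation of 7, or retro-aldol cleavage of the dialkoxide before ring closure, each of which returns 7. Fallback, setting out from 6 and coming back at 10: the order of ring opening and C–C bond formation is reversed. Lactone 6 is deprotonated with LiHMDS in THF at −100 to −78 °C; its enolate cannot expel the ring oxygen because that C–O bond lies in the nodal plane of the enolate π system. It is trapped at once with 8 to give ethyl 2-hydroxy-2-[(4R)-2-oxo-4-{15-[(tert-butyldimethylsilyl)oxy]pentadecyl}oxetan-3-yl]propanoate F1. K2CO3-catalysed alcoholysis of F1 in allyl alcohol then opens the four-membered ring at the acyl carbon to give 9, which closes to 10 with catalytic PPTS as in the main route.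

2. Step 6. What may go wrong: incomplete sulfonylation of the hindered tertiary hydroxyl, elimination toward the methyl group, or slow amine-mediated loss of configuration at C5 through γ-deprotonation of the product. Fallback, setting out from 10 and coming back at 12: a base-free thermal syn-elimination replaces the E1cB process. Heating 10 with Burgess reagent (benzene, 50 °C) should form the sulfamate ester prop-2-en-1-yl (2R)-2-{15-[(tert-butyldimethylsilyl)oxy]pentadecyl}-4-{[(methoxycarbonyl)sulfamoyl]oxy}-4-methyl-5-oxooxolane-3-carboxylate triethylammonium salt F2, which fragments through a cyclic transition state. Diastereomers with a syn C4–H should give 12 directly; the others should give the exocyclic alkene prop-2-en-1-yl (2R)-2-{15-[(tert-butyldimethylsilyl)oxy]pentadecyl}-4-methylidene-5-oxooxolane-3-carboxylate F3. A catalytic amount of Et3N at 0 °C then moves the double bond of F3 into the ring, by removal of the ester-activated allylic C4–H and reprotonation at the exocyclic carbon, to give 12.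

3. Step 3. What may go wrong: insufficient enantioface discrimination, slow turnover because the waxy aldehyde is poorly soluble at −50 °C, or consumption of ketene by dimerisation. Fallback, setting out from 3 and coming back at 7: the C5 stereocentre is set by ketone reduction instead of cycloaddition. SnCl2-catalysed Roskamp homologation of 3 with methyl diazoacetate (CH2Cl2, rt) gives methyl 18-[(tert-butyldimethylsilyl)oxy]-3-oxooctadecanoate F4. Noyori hydrogenation (RuCl2[(R)-BINAP], H2, MeOH) should give methyl (3R)-18-[(tert-butyldimethylsilyl)oxy]-3-hydroxyoctadecanoate F5; the (R)-ligand is the one that gives (R)-3-hydroxy esters from simple 3-oxo esters. Ti(OiPr)4-catalysed transesterification of F5 in allyl alcohol then gives 7.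

**Further compounds**

F1 | step 5 | ethyl 2-hydroxy-2-[(4R)-2-oxo-4-{15-[(tert-butyldimethylsilyl)oxy]pentadecyl}oxetan-3-yl]propanoate | CCOC(=O)C(C)(O)C1C(=O)O[C@@H]1CCCCCCCCCCCCCCCO[Si](C)(C)C(C)(C)C
F2 | step 6 | prop-2-en-1-yl (2R)-2-{15-[(tert-butyldimethylsilyl)oxy]pentadecyl}-4-{[(methoxycarbonyl)sulfamoyl]oxy}-4-methyl-5-oxooxolane-3-carboxylate triethylammonium salt | C=CCOC(=O)C1[C@@H](CCCCCCCCCCCCCCCO[Si](C)(C)C(C)(C)C)OC(=O)C1(C)OS(=O)(=O)[N-]C(=O)OC.CC[NH+](CC)CC
F3 | step 6 | prop-2-en-1-yl (2R)-2-{15-[(tert-butyldimethylsilyl)oxy]pentadecyl}-4-methylidene-5-oxooxolane-3-carboxylate | C=CCOC(=O)C1[C@@H](CCCCCCCCCCCCCCCO[Si](C)(C)C(C)(C)C)OC(=O)C1=C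
F4 | step 3 | methyl 18-[(tert-butyldimethylsilyl)oxy]-3-oxooctadecanoate | COC(=O)CC(=O)CCCCCCCCCCCCCCCO[Si](C)(C)C(C)(C)C
F5 | step 3 | methyl (3R)-18-[(tert-butyldimethylsilyl)oxy]-3-hydroxyoctadecanoate | COC(=O)C[C@H](O)CCCCCCCCCCCCCCCO[Si](C)(C)C(C)(C)C
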